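**Plan**
- Retrosynthesis: after the acetate, ring B is cut at C8=C9 and at C5–C6, and the C4 methyl is removed. This frees a four-carbon linchpin (C6–C7–C8 with its methyl, as 3-methylbut-3-enyl Grignard) and a ring A enoate that already carries the whole side chain on C10. The enoate is cut at C4–C19 (carbonylation of an enol triflate) and at C10–C9 (conjugate addition of the side-chain alkenyl unit to 3-methylcyclohex-2-en-1-one).
- Forward order: side chain from hexa-1,5-diyne, then ring A receives its quaternary C10, then ring B is annulated in one flask (1,4-addition at C5, methylation at C4, ring-closing metathesis to C8=C9), then the acetate.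
- Enabling feature: C5 is the β-carbon of the C4 ester in ring A, C9 can be the inner carbon of a 1,1-disubstituted olefin on C10, and the two sites lie 1,3 across the quaternary, non-conjugating C10. No single concerted event spans them, so one C6–C7–C8 unit, nucleophilic at C6 and olefinic at C8, bridges them in two linked stages and closes ring B with its tetrasubstituted double bond.
- Stereochemistry: C10 from the chiral copper catalyst; C5 and C4 from C10 by substrate control in the key step; 13E from syn-carbometalation.

Key step: step 5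

Remark: labdane numbering is used (C19 is the ester carbon on C4, C17 the methyl on C8); the enantiomer of the chiral carbene ligand that gives 10S is assumed to be available.

**Step 1**
Reactants: 1 hexa-1,5-diyne
Product: 3 (2E)-3-methylhept-2-en-6-yn-1-ol, via alkenylalane 2 (not isolated)
Conditions: Me3Al, Cp2ZrCl2 (0.2 equiv), CH2Cl2, 0 to 23 °C, 1 in threefold excess; then (CH2O)n, 23 °C; aqueous work-up
Reagents that add atoms: trimethylaluminium, C[Al](C)C; formaldehyde (as paraformaldehyde), C=O
Why: Zirconium-catalysed carboalumination of a terminal alkyne (Negishi carboalumination) adds methyl and aluminium syn with methyl on the internal carbon, and hydroxymethylation of the alkenylalane with retention should give the 13E allylic alcohol, the excess of 1 keeping the second alkyne untouched.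

**Step 2**
Reactants: 3 (2E)-3-methylhept-2-en-6-yn-1-ol
Product: 4 tert-butyl(dimethyl){[(2E)-3-methylhept-2-en-6-yn-1-yl]oxy}silane
Conditions: TBSCl, imidazole, CH2Cl2, 23 °C
Reagents that add atoms: tert-butyldimethylsilyl chloride, CC(C)(C)[Si](C)(C)Cl
Why: Imidazole-promoted silylation masks the primary alcohol against the organoaluminium, organolithium and Grignard reagents used next and creates no stereocentre.

**Step 3**
Reactants: 4 tert-butyl(dimethyl){[(2E)-3-methylhept-2-en-6-yn-1-yl]oxy}silane; 5 3-methylcyclohex-2-en-1-one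
Product: 8 (3S)-3-methyl-3-{(5E)-7-[(tert-butyldimethylsilyl)oxy]-5-methylhepta-1,5-dien-2-yl}cyclohex-1-en-1-yl trifluoromethanesulfonate, via alkenylalane 6 (not isolated), via aluminium enolate 7 (not isolated)
Conditions: iBu2AlH, NiCl2(dppp) (0.03 equiv), THF, 23 °C; then 5, CuCl2·2H2O (0.05 equiv), chiral sulfonate-bearing imidazolinium salt (0.055 equiv), −30 °C; then MeLi, −78 °C; PhNTf2, −78 to 0 °C
Reagents that add atoms: N-phenylbis(trifluoromethanesulfonimide), O=S(=O)(N(c1ccccc1)S(=O)(=O)C(F)(F)F)C(F)(F)F
Why: Nickel-catalysed α-selective hydroalumination puts aluminium on the internal alkyne carbon, copper-catalysed asymmetric conjugate addition of this alkenylalane to the β-methyl enone builds the C10 quaternary centre with the S configuration dictated by the chiral carbene ligand, and triflation of the regiodefined enolate through its MeLi ate complex fixes the C4=C5 double bond.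

**Step 4**
Reactants: 8 (3S)-3-methyl-3-{(5E)-7-[(tert-butyldimethylsilyl)oxy]-5-methylhepta-1,5-dien-2-yl}cyclohex-1-en-1-yl trifluoromethanesulfonate
Product: 9 methyl (3S)-3-methyl-3-{(5E)-7-[(tert-butyldimethylsilyl)oxy]-5-methylhepta-1,5-dien-2-yl}cyclohex-1-ene-1-carboxylate
Conditions: Pd(OAc)2 (0.05 equiv), PPh3 (0.1 equiv), CO (1 atm), MeOH, Et3N, DMF, 60 °C
Reagents that add atoms: carbon monoxide, [C-]#[O+]; methanol, CO
Why: Palladium-catalysed methoxycarbonylation of an enol triflate (oxidative addition to zerovalent palladium, CO insertion, methanolysis) should give the conjugated methyl ester that carries C19 and makes C5 an acceptor carbon, with no stereocentre touched.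

**Step 5**
Reactants: 9 methyl (3S)-3-methyl-3-{(5E)-7-[(tert-butyldimethylsilyl)oxy]-5-methylhepta-1,5-dien-2-yl}cyclohex-1-ene-1-carboxylate; 10 4-bromo-2-methylbut-1-ene
Product: 14 methyl (4S,5R,10S)-15-[(tert-butyldimethylsilyl)oxy]labda-8,13E-dien-19-oate, via Grignard reagent 11 (not isolated), via magnesium enolate 12 (not isolated), via triene ester 13 (not isolated)
Conditions: a) Mg, THF (10 to 11), then 9, CuBr·SMe2 (0.2 equiv), THF, −40 to 0 °C; b) MeI, DMPU, 0 to 23 °C; c) MeOH quench, silica plug, solvent switch to toluene (no isolation), second-generation Hoveyda–Grubbs catalyst RuCl2(H2IMes)(=CH-C6H4-2-OiPr) (0.1 equiv), 100 °C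
Reagents that add atoms: iodomethane, CI
Why: The alkylcopper species formed from 11 adds 1,4 to the C4=C5 enoate (π-complexation, carbon–copper bond formation at C5, reductive elimination) to make C5–C6, the magnesium ester enolate 12 is methylated at C4, and the ruthenium alkylidene then couples the two 1,1-disubstituted olefins by [2+2] cycloaddition and cycloreversion with loss of ethene to make C8=C9. The closest known reaction types are the copper-catalysed conjugate addition of Grignard reagents to cyclohex-1-enecarboxylates with alkylation of the enolate, and the ring-closing metathesis that gives tetrasubstituted cyclohexenes beside a quaternary carbon. Ring B is the only ring closed, as a six-membered ring by metathesis of a 1,7-diene in which both new olefin carbons become ring members. C5 is set by attack of the copper reagent on the enoate face opposite the larger sp2-bound alkenyl group on C10 (the face of the C10 methyl), and C4 by methylation of the exocyclic enolate on the face opposite both the new C5 chain and the C10 methyl, which leaves the ester axial. The step needs 1,4- rather than 1,2-addition, carbon rather than oxygen methylation, and metathesis at the two terminal olefins rather than at C13=C14; copper catalysis at low temperature, the soft methyl iodide and the inertness of trisubstituted olefins to this catalyst should secure these. The trans relation of the C5 and C10 chains in 13 places both olefins equatorial, so closure should give the trans-fused decalin.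

**Step 6**
Reactants: 14 methyl (4S,5R,10S)-15-[(tert-butyldimethylsilyl)oxy]labda-8,13E-dien-19-oate
Product: 15 methyl (4S,5R,10S)-15-hydroxylabda-8,13E-dien-19-oate
Conditions: Bu4NF, THF, 0 to 23 °C
Reagents that add atoms: none
Why: Fluoride-induced desilylation cleaves the silicon–oxygen bond selectively and should leave the hindered axial methyl ester and both olefins untouched.

**Step 7**
Reactants: 15 methyl (4S,5R,10S)-15-hydroxylabda-8,13E-dien-19-oate
Product: 16 methyl (4S,5R,10S)-15-acetoxylabda-8,13E-dien-19-oate (CNP0206695.1)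
Conditions: Ac2O, pyridine, DMAP (0.05 equiv), CH2Cl2, 23 °C
Reagents that add atoms: acetic anhydride, CC(=O)OC(C)=O
Why: DMAP-catalysed acylation of a primary allylic alcohol with an anhydride should give the acetate without allylic transposition.

**Compound list**
1 | hexa-1,5-diyne | C#CCCC#C | starting material
2 | dimethyl[(1E)-2-methylhex-1-en-5-yn-1-yl]alumane | C#CCC/C(C)=C/[Al](C)C | intermediate
3 | (2E)-3-methylhept-2-en-6-yn-1-ol | C#CCC/C(C)=C/CO | intermediate
4 | tert-butyl(dimethyl){[(2E)-3-methylhept-2-en-6-yn-1-yl]oxy}silane | C#CCC/C(C)=C/CO[Si](C)(C)C(C)(C)C | intermediate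
5 | 3-methylcyclohex-2-en-1-one | CC1=CC(=O)CCC1 | starting material
6 | {(5E)-7-[(tert-butyldimethylsilyl)oxy]-5-methylhepta-1,5-dien-2-yl}bis(2-methylpropyl)alumane | C=C(CC/C(C)=C/CO[Si](C)(C)C(C)(C)C)[Al](CC(C)C)CC(C)C | intermediate
7 | bis(2-methylpropyl)aluminium (3S)-3-methyl-3-{(5E)-7-[(tert-butyldimethylsilyl)oxy]-5-methylhepta-1,5-dien-2-yl}cyclohex-1-en-1-olate | CC(C)C[Al](CC(C)C)OC1=C[C@@](C)(C(=C)CC/C(C)=C/CO[Si](C)(C)C(C)(C)C)CCC1 | intermediate
8 | (3S)-3-methyl-3-{(5E)-7-[(tert-butyldimethylsilyl)oxy]-5-methylhepta-1,5-dien-2-yl}cyclohex-1-en-1-yl trifluoromethanesulfonate | O=S(=O)(OC1=C[C@@](C)(C(=C)CC/C(C)=C/CO[Si](C)(C)C(C)(C)C)CCC1)C(F)(F)F | intermediate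
9 | methyl (3S)-3-methyl-3-{(5E)-7-[(tert-butyldimethylsilyl)oxy]-5-methylhepta-1,5-dien-2-yl}cyclohex-1-ene-1-carboxylate | COC(=O)C1=C[C@@](C)(C(=C)CC/C(C)=C/CO[Si](C)(C)C(C)(C)C)CCC1 | intermediate
10 | 4-bromo-2-methylbut-1-ene | C=C(C)CCBr | starting material
11 | (3-methylbut-3-en-1-yl)magnesium bromide | C=C(C)CC[Mg]Br | intermediate
12 | bromomagnesium ester enolate of methyl (2R,3S)-3-methyl-2-(3-methylbut-3-en-1-yl)-3-{(5E)-7-[(tert-butyldimethylsilyl)oxy]-5-methylhepta-1,5-dien-2-yl}cyclohexane-1-carboxylate (enolate double bond exocyclic at C4) | COC(O[Mg]Br)=C1CCC[C@](C)(C(=C)CC/C(C)=C/CO[Si](C)(C)C(C)(C)C)[C@H]1CCC(C)=C | intermediate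
13 | methyl (1S,2R,3S)-1,3-dimethyl-2-(3-methylbut-3-en-1-yl)-3-{(5E)-7-[(tert-butyldimethylsilyl)oxy]-5-methylhepta-1,5-dien-2-yl}cyclohexane-1-carboxylate | COC(=O)[C@@]1(C)CCC[C@](C)(C(=C)CC/C(C)=C/CO[Si](C)(C)C(C)(C)C)[C@H]1CCC(C)=C | intermediate
14 | methyl (4S,5R,10S)-15-[(tert-butyldimethylsilyl)oxy]labda-8,13E-dien-19-oate | COC(=O)[C@@]1(C)CCC[C@]2(C)C(CC/C(C)=C/CO[Si](C)(C)C(C)(C)C)=C(C)CC[C@@H]12 | intermediate
15 | methyl (4S,5R,10S)-15-hydroxylabda-8,13E-dien-19-oate | COC(=O)[C@@]1(C)CCC[C@]2(C)C(CC/C(C)=C/CO)=C(C)CC[C@@H]12 | intermediate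
16 | methyl (4S,5R,10S)-15-acetoxylabda-8,13E-dien-19-oate | COC(=O)[C@@]1(C)CCC[C@]2(C)C(CC/C(C)=C/COC(C)=O)=C(C)CC[C@@H]12 | target

Total step count: 7. Longest linear sequence: 7 steps (1 to 16).

**Steps most likely to fail**

Step 5. The 1,4-addition may discriminate too little between the methyl and alkenyl groups on C10, and a wrong C5 centre cannot be repaired later because C5 is not epimerisable beside the ester. Salts carried into the metathesis stage may also stall the ruthenium catalyst. The fallback sets out from aluminium enolate 7 and returns at 14; it makes C5 epimerisable by keeping C4 as a ketone until ring B exists. Enolate 7 is activated with MeLi and alkylated at C5 with 3-methylbut-3-en-1-yl trifluoromethanesulfonate to give (3S)-3-methyl-2-(3-methylbut-3-en-1-yl)-3-{(5E)-7-[(tert-butyldimethylsilyl)oxy]-5-methylhepta-1,5-dien-2-yl}cyclohexan-1-one F1. Ring-closing metathesis followed by equilibration with NaOMe should give the trans-fused (5R,10S)-15-[(tert-butyldimethylsilyl)oxy]-18,19-dinorlabda-8,13E-dien-4-one F2. Kinetic enolisation towards C3 with LiN(iPr)2 and trapping with PhNTf2 gives (5R,10S)-15-[(tert-butyldimethylsilyl)oxy]-18,19-dinorlabda-3,8,13E-trien-4-yl trifluoromethanesulfonate F3. Palladium-catalysed methoxycarbonylation gives methyl (5R,10S)-15-[(tert-butyldimethylsilyl)oxy]-18-norlabda-3,8,13E-trien-19-oate F4. Conjugate reduction with LiBH(sBu)3 and trapping of the ester enolate with MeI on the face opposite the axial C10 methyl should then give 14.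

Step 3. The hydroalumination may not be fully α-selective, and the hindered 1,1-disubstituted alkenyl group may transfer slowly or with low enantioselectivity. The fallback sets out from 4 and returns at 8; it builds C10 by adding methyl to an alkenyl enone instead of alkenyl to a methyl enone. Copper-catalysed Markovnikov protoboration of 4 (B2pin2, MeOH, (NHC)CuCl) gives tert-butyl(dimethyl){[(2E)-3-methyl-6-(4,4,5,5-tetramethyl-1,3,2-dioxaborolan-2-yl)hepta-2,6-dien-1-yl]oxy}silane F5. Suzuki coupling with 3-bromocyclohex-2-en-1-one (Pd(PPh3)4, K3PO4) gives 3-{(5E)-7-[(tert-butyldimethylsilyl)oxy]-5-methylhepta-1,5-dien-2-yl}cyclohex-2-en-1-one F6. Copper-catalysed asymmetric 1,4-addition of Me3Al with a chiral phosphoramidite, then MeLi and PhNTf2, should give 8.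

Step 1. The second terminal alkyne may also be carboaluminated, or its acidic hydrogen may protonate the alkenylalane. The fallback starts from commercial hex-5-yn-2-one instead of 1 (no numbered compound precedes step 1) and returns at 3; it uses carbonyl olefination in place of carbometalation. Horner–Wadsworth–Emmons reaction with triethyl phosphonoacetate gives ethyl (2E)-3-methylhept-2-en-6-ynoate F7, the Z isomer being removed by chromatography, and reduction with iBu2AlH gives 3.

**Further compounds**
F1 | step 5 | (3S)-3-methyl-2-(3-methylbut-3-en-1-yl)-3-{(5E)-7-[(tert-butyldimethylsilyl)oxy]-5-methylhepta-1,5-dien-2-yl}cyclohexan-1-one | O=C1CCC[C@](C)(C(=C)CC/C(C)=C/CO[Si](C)(C)C(C)(C)C)C1CCC(C)=C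
F2 | step 5 | (5R,10S)-15-[(tert-butyldimethylsilyl)oxy]-18,19-dinorlabda-8,13E-dien-4-one | O=C1CCC[C@]2(C)C(CC/C(C)=C/CO[Si](C)(C)C(C)(C)C)=C(C)CC[C@@H]12
F3 | step 5 | (5R,10S)-15-[(tert-butyldimethylsilyl)oxy]-18,19-dinorlabda-3,8,13E-trien-4-yl trifluoromethanesulfonate | O=S(=O)(OC1=CCC[C@]2(C)C(CC/C(C)=C/CO[Si](C)(C)C(C)(C)C)=C(C)CC[C@@H]12)C(F)(F)F
F4 | step 5 | methyl (5R,10S)-15-[(tert-butyldimethylsilyl)oxy]-18-norlabda-3,8,13E-trien-19-oate | COC(=O)C1=CCC[C@]2(C)C(CC/C(C)=C/CO[Si](C)(C)C(C)(C)C)=C(C)CC[C@@H]12
F5 | step 3 | tert-butyl(dimethyl){[(2E)-3-methyl-6-(4,4,5,5-tetramethyl-1,3,2-dioxaborolan-2-yl)hepta-2,6-dien-1-yl]oxy}silane | C=C(B1OC(C)(C)C(C)(C)O1)CC/C(C)=C/CO[Si](C)(C)C(C)(C)C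
F6 | step 3 | 3-{(5E)-7-[(tert-butyldimethylsilyl)oxy]-5-methylhepta-1,5-dien-2-yl}cyclohex-2-en-1-one | O=C1C=C(C(=C)CC/C(C)=C/CO[Si](C)(C)C(C)(C)C)CCC1
F7 | step 1 | ethyl (2E)-3-methylhept-2-en-6-ynoate | C#CCC/C(C)=C/C(=O)OCC
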